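**Strategy**

Ring B (C1–C2–C3–C4–C4a–C8a, naphthalene numbering of the target) is cut into two three-carbon pieces: the arene-bound C4a–C8a–C1 unit of an ortho-iodoaryl pentenoate and C2–C3–C4 of 2-methylpenta-1,4-diene. One palladium-catalysed Heck/chain-walk/allylic-alkylation annulation joins C4 to aryl carbon C4a and the dienolate γ-carbon C1 to C2. It sets the C1 quaternary and C2 tertiary stereocentres and leaves the diene's 1,1-disubstituted alkene as the isopropenyl group. It exploits the 1,3-relationship of C4a and C1 across sp2 C8a and the vinylogous nucleophilicity of C1 in the pentenoate dienolate. Ring C, a para-peroxyquinol, is finally unveiled from the phenol with singlet oxygen.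

Key step: step 6

Remarks on the chemistry:
- Locants are those of the target name throughout: C1 is the quaternary carbon, C2 the isopropenyl-bearing CH, C4a the hydroperoxide carbon. The saturated ring is called ring B and the oxygenated ring is called ring C.
- Assumption: the sense of induction of the chiral ligand in step 6 cannot be predicted for a new reaction. The ligand L* is written as (Sa)-1,1'-binaphthalene-2,2'-diyl N,N-bis[(R)-1-phenylethyl]phosphoramidite; its antipode is used if a test run shows the opposite sense.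
- Compound 7 is drawn as the E isomer; the Wittig step is expected to give an E/Z mixture, and both isomers give the same dienolate in step 6.

**Route**

Step 1
Reactants: 1 3-chloro-2-methylphenol
Product: 2 (3-chloro-2-methylphenoxy)tri(propan-2-yl)silane
Conditions: TIPSCl, imidazole, DMF, rt
Reagents that add atoms: triisopropylsilyl chloride CC(C)[Si](Cl)(C(C)C)C(C)C
Why: Standard imidazole-promoted silylation of a phenol; the bulky triisopropylsilyl ether should survive carbonate bases, shield its ortho position in the later iodination and be removable with fluoride without touching alkenes or the ester.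

Step 2
Reactants: 2 (3-chloro-2-methylphenoxy)tri(propan-2-yl)silane
Product: 3 [3-chloro-2-methyl-5-(4,4,5,5-tetramethyl-1,3,2-dioxaborolan-2-yl)phenoxy]tri(propan-2-yl)silane
Conditions: B2pin2, [Ir(OMe)(cod)]2 (1.5 mol%), 4,4'-di-tert-butyl-2,2'-bipyridine (3 mol%), cyclohexane, 80 °C
Reagents that add atoms: bis(pinacolato)diboron CC1(C)OB(OC1(C)C)B1OC(C)(C)C(C)(C)O1
Why: Sterically governed iridium-catalysed arene C–H borylation (Hartwig–Miyaura–Smith type) should functionalise only the C5–H of the 1,2,3-trisubstituted ring, the one C–H with no ortho substituent, which places boron meta to both chlorine and the silyloxy group.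

Step 3
Reactants: 3 [3-chloro-2-methyl-5-(4,4,5,5-tetramethyl-1,3,2-dioxaborolan-2-yl)phenoxy]tri(propan-2-yl)silane
Product: 4 1-[3-chloro-4-methyl-5-(triisopropylsilyloxy)phenyl]ethan-1-one
Conditions: Ac2O, Pd(OAc)2 (3 mol%), P(4-MeOC6H4)3 (7 mol%), THF, H2O (2.5 equiv), 60 °C
Reagents that add atoms: acetic anhydride CC(=O)OC(C)=O
Why: Suzuki–Miyaura-type acylation (coupling of an arylboron compound with a carboxylic anhydride through an acylpalladium acetate, the pinacol ester being hydrolysed in situ) should give the methyl ketone, while the aryl chloride is inert to a triarylphosphine catalyst at this temperature.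

Step 4
Reactants: 4 1-[3-chloro-4-methyl-5-(triisopropylsilyloxy)phenyl]ethan-1-one
Product: 5 1-[3-chloro-2-iodo-4-methyl-5-(triisopropylsilyloxy)phenyl]ethan-1-one
Conditions: I2, AgO2CCF3, CHCl3, rt, dark
Reagents that add atoms: iodine II
Why: Electrophilic aromatic iodination with silver-activated iodine should occur para to the silyloxy donor, because the only other activated site lies buried between the triisopropylsilyloxy and acetyl groups, and the non-enolising conditions should avoid α-iodination of the ketone.

Step 5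
Reactants: 5 1-[3-chloro-2-iodo-4-methyl-5-(triisopropylsilyloxy)phenyl]ethan-1-one
Product: 7 methyl (3E)-4-[3-chloro-2-iodo-4-methyl-5-(triisopropylsilyloxy)phenyl]pent-3-enoate, via sodium carboxylate 6 (not isolated)
Conditions: Ph3P(CH2CH2CO2H)Br, NaN(SiMe3)2 (3 equiv), THF, 0 °C to rt; then MeI, DMF, rt
Reagents that add atoms: (2-carboxyethyl)triphenylphosphonium bromide OC(=O)CC[P+](c1ccccc1)(c1ccccc1)c1ccccc1.[Br-]; iodomethane CI
Why: Wittig olefination with the carboxylate-bearing non-stabilised ylide is the standard route from acetophenones to 4-arylpent-3-enoic acids, and in situ SN2 methylation of the carboxylate should deliver the ester.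

Step 6
Reactants: 7 methyl (3E)-4-[3-chloro-2-iodo-4-methyl-5-(triisopropylsilyloxy)phenyl]pent-3-enoate; 8 2-methylpenta-1,4-diene
Product: 10 methyl (2E)-3-[(1R,2R)-5-chloro-1,6-dimethyl-2-(prop-1-en-2-yl)-7-(triisopropylsilyloxy)-1,2,3,4-tetrahydronaphthalen-1-yl]prop-2-enoate, via aryl diene 9 (not isolated)
Conditions: 8 (5 equiv), Pd2(dba)3 (5 mol%), L* (22 mol%), Cs2CO3 (2 equiv), 1,4-dioxane, 70 °C, sealed tube
Reagents that add atoms: none
Why: Proposed new method: zerovalent palladium inserts into the C–I bond, the arylpalladium adds to the monosubstituted alkene of 8 with aryl carbon C4a bonding to the terminal CH2 (C4–C4a bond), β-hydride elimination and re-addition (through diene 9, which stays on the metal hydride) shift palladium into an η3-2-methylallyl complex ending at C2, and the caesium dienolate of 7 attacks C2 with its γ-carbon C1 on the face opposite to palladium (C1–C2 bond). The closest known reactions are the Larock carboannulation of 1,4-dienes by ortho-iodoaryl malonates and enantioselective Heck/Tsuji–Trost couplings of aryl iodides with dienes and stabilised carbanions; new are the vinylogous ester pronucleophile, the quaternary centre and asymmetric induction in the chain-walking variant. Ring B closes in a 6-exo mode on the allyl terminus, the rest of the allyl unit staying outside the ring as the isopropenyl group. C2 is controlled by the chiral phosphoramidite, which selects one face of the allyl ligand after fast η3–η1–η3 equilibration through its CH2 terminus, and C1 is controlled relative to C2 by a chair-like transition state in which the allylpalladium unit and the larger enoate arm are both pseudo-equatorial, so that the C1 methyl ends up cis to the isopropenyl group. The step needs C–I over C–Cl insertion (bond strengths), insertion at the unhindered vinyl group of 8, diene insertion ahead of enolate arylation (excess 8, weak heterogeneous base) and γ-attack at C2 (α-attack or attack at the CH2 allyl terminus would need an eight-membered ring).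

Step 7
Reactants: 10 methyl (2E)-3-[(1R,2R)-5-chloro-1,6-dimethyl-2-(prop-1-en-2-yl)-7-(triisopropylsilyloxy)-1,2,3,4-tetrahydronaphthalen-1-yl]prop-2-enoate
Product: 11 methyl 3-[(1R,2R)-5-chloro-1,6-dimethyl-2-(prop-1-en-2-yl)-7-(triisopropylsilyloxy)-1,2,3,4-tetrahydronaphthalen-1-yl]propanoate
Conditions: Cu(OAc)2·H2O (5 mol%), 1,2-(Ph2P)2C6H4 (5 mol%), (Me2SiH)2O, t-BuOH, toluene, rt
Reagents that add atoms: none
Why: Conjugate reduction by phosphine-ligated CuH (Stryker/Lipshutz type, turned over by the silane) should be selective for the enoate, leaving the isopropenyl group, the aryl chloride, the silyl ether and both stereocentres untouched.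

Step 8
Reactants: 11 methyl 3-[(1R,2R)-5-chloro-1,6-dimethyl-2-(prop-1-en-2-yl)-7-(triisopropylsilyloxy)-1,2,3,4-tetrahydronaphthalen-1-yl]propanoate
Product: 12 methyl 3-[(1R,2R)-5-ethenyl-1,6-dimethyl-2-(prop-1-en-2-yl)-7-(triisopropylsilyloxy)-1,2,3,4-tetrahydronaphthalen-1-yl]propanoate
Conditions: CH2=CHBpin, Pd(OAc)2 (5 mol%), SPhos (10 mol%), K3PO4, toluene/H2O (10:1), 90 °C
Reagents that add atoms: 2-ethenyl-4,4,5,5-tetramethyl-1,3,2-dioxaborolane C=CB1OC(C)(C)C(C)(C)O1
Why: Suzuki–Miyaura coupling of the di-ortho-substituted aryl chloride should work with the dialkylbiarylphosphine SPhos, and the vinyl group is introduced only now so that it never meets the iodination or the arylpalladium of step 6.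

Step 9
Reactants: 12 methyl 3-[(1R,2R)-5-ethenyl-1,6-dimethyl-2-(prop-1-en-2-yl)-7-(triisopropylsilyloxy)-1,2,3,4-tetrahydronaphthalen-1-yl]propanoate
Product: 13 methyl 3-[(1R,2R)-5-ethenyl-7-hydroxy-1,6-dimethyl-2-(prop-1-en-2-yl)-1,2,3,4-tetrahydronaphthalen-1-yl]propanoate
Conditions: n-Bu4NF, AcOH, THF, 0 °C
Reagents that add atoms: none
Why: Fluoride-induced cleavage of the aryl silyl ether, buffered with acetic acid so that the phenoxide does not attack the ester, should free the phenol without touching a stereocentre.

Step 10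
Reactants: 13 methyl 3-[(1R,2R)-5-ethenyl-7-hydroxy-1,6-dimethyl-2-(prop-1-en-2-yl)-1,2,3,4-tetrahydronaphthalen-1-yl]propanoate
Product: 14 trigonochinene C, methyl 3-[(1R,2R,4aR)-5-ethenyl-4a-hydroperoxy-1,6-dimethyl-7-oxo-2-(prop-1-en-2-yl)-1,2,3,4,4a,7-hexahydronaphthalen-1-yl]propanoate
Conditions: O2, 5,10,15,20-tetraphenylporphyrin (1 mol%), visible light, CH2Cl2/MeOH (9:1), −20 °C
Reagents that add atoms: dioxygen O=O
Why: Dearomative hydroperoxidation of a 4-alkylphenol by singlet oxygen (formal [4+2]/ene addition, the standard entry to para-peroxyquinols) should be chemoselective because the electron-rich phenol reacts faster than the 1,1-disubstituted alkene and the twisted styrene, and the C4a stereocentre is set by substrate control, oxygen being expected on the face that carries the small C1 methyl (anti to the propanoate arm) through the chair-like pathway that keeps the arm and the isopropenyl group equatorial.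

**Compound list**

1 | 3-chloro-2-methylphenol | Cc1c(O)cccc1Cl | starting material
2 | (3-chloro-2-methylphenoxy)tri(propan-2-yl)silane | Cc1c(O[Si](C(C)C)(C(C)C)C(C)C)cccc1Cl | intermediate
3 | [3-chloro-2-methyl-5-(4,4,5,5-tetramethyl-1,3,2-dioxaborolan-2-yl)phenoxy]tri(propan-2-yl)silane | Cc1c(O[Si](C(C)C)(C(C)C)C(C)C)cc(B2OC(C)(C)C(C)(C)O2)cc1Cl | intermediate
4 | 1-[3-chloro-4-methyl-5-(triisopropylsilyloxy)phenyl]ethan-1-one | CC(=O)c1cc(Cl)c(C)c(O[Si](C(C)C)(C(C)C)C(C)C)c1 | intermediate
5 | 1-[3-chloro-2-iodo-4-methyl-5-(triisopropylsilyloxy)phenyl]ethan-1-one | CC(=O)c1cc(O[Si](C(C)C)(C(C)C)C(C)C)c(C)c(Cl)c1I | intermediate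
6 | sodium (3E)-4-[3-chloro-2-iodo-4-methyl-5-(triisopropylsilyloxy)phenyl]pent-3-enoate | C/C(=C\CC(=O)[O-])c1cc(O[Si](C(C)C)(C(C)C)C(C)C)c(C)c(Cl)c1I.[Na+] | intermediate (not isolated)
7 | methyl (3E)-4-[3-chloro-2-iodo-4-methyl-5-(triisopropylsilyloxy)phenyl]pent-3-enoate | C/C(=C\CC(=O)OC)c1cc(O[Si](C(C)C)(C(C)C)C(C)C)c(C)c(Cl)c1I | intermediate
8 | 2-methylpenta-1,4-diene | C=CCC(C)=C | starting material
9 | methyl (3E)-4-{3-chloro-4-methyl-2-[(2E)-4-methylpenta-2,4-dien-1-yl]-5-(triisopropylsilyloxy)phenyl}pent-3-enoate | C/C(=C\CC(=O)OC)c1cc(O[Si](C(C)C)(C(C)C)C(C)C)c(C)c(Cl)c1C/C=C/C(C)=C | intermediate (not isolated)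
10 | methyl (2E)-3-[(1R,2R)-5-chloro-1,6-dimethyl-2-(prop-1-en-2-yl)-7-(triisopropylsilyloxy)-1,2,3,4-tetrahydronaphthalen-1-yl]prop-2-enoate | Clc1c(C)c(O[Si](C(C)C)(C(C)C)C(C)C)cc2c1CC[C@H](C(=C)C)[C@@]2(C)/C=C/C(=O)OC | intermediate
11 | methyl 3-[(1R,2R)-5-chloro-1,6-dimethyl-2-(prop-1-en-2-yl)-7-(triisopropylsilyloxy)-1,2,3,4-tetrahydronaphthalen-1-yl]propanoate | Clc1c(C)c(O[Si](C(C)C)(C(C)C)C(C)C)cc2c1CC[C@H](C(=C)C)[C@@]2(C)CCC(=O)OC | intermediate
12 | methyl 3-[(1R,2R)-5-ethenyl-1,6-dimethyl-2-(prop-1-en-2-yl)-7-(triisopropylsilyloxy)-1,2,3,4-tetrahydronaphthalen-1-yl]propanoate | C=Cc1c(C)c(O[Si](C(C)C)(C(C)C)C(C)C)cc2c1CC[C@H](C(=C)C)[C@@]2(C)CCC(=O)OC | intermediate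
13 | methyl 3-[(1R,2R)-5-ethenyl-7-hydroxy-1,6-dimethyl-2-(prop-1-en-2-yl)-1,2,3,4-tetrahydronaphthalen-1-yl]propanoate | C=Cc1c(C)c(O)cc2c1CC[C@H](C(=C)C)[C@@]2(C)CCC(=O)OC | intermediate
14 | trigonochinene C, methyl 3-[(1R,2R,4aR)-5-ethenyl-4a-hydroperoxy-1,6-dimethyl-7-oxo-2-(prop-1-en-2-yl)-1,2,3,4,4a,7-hexahydronaphthalen-1-yl]propanoate | C=CC1=C(C)C(=O)C=C2[C@]1(OO)CC[C@H](C(=C)C)[C@@]2(C)CCC(=O)OC | target

**Step count and risks**

Total step count: 10. Longest linear sequence: 10 steps (from 1).

Steps most likely to fail: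

Step 6 (proposed new method). The arylpalladium iodide may be captured by the caesium dienolate before the diene inserts (intramolecular α-arylation to an indene). The allylpalladium may also lose hydride to a triene instead of cyclising, or the ring closure may proceed with poor face selection at C1 or C2. The fallback uses known reactions and makes the two ring bonds in separate operations. It sets out from 7 and comes back at 10. Negishi coupling of 7 with CH2=CHCH2CH2ZnBr (Pd(OAc)2, SPhos, THF, 40 °C) should give methyl (3E)-4-[2-(but-3-en-1-yl)-3-chloro-4-methyl-5-(triisopropylsilyloxy)phenyl]pent-3-enoate F1, which already holds the C4–C4a bond. Cross-metathesis with 2-methylallyl acetate (second-generation Hoveyda–Grubbs catalyst, CH2Cl2, 40 °C) should give methyl (3E)-4-{2-[(3E)-5-acetoxy-4-methylpent-3-en-1-yl]-3-chloro-4-methyl-5-(triisopropylsilyloxy)phenyl}pent-3-enoate F2; its alkene geometry is irrelevant. Deprotonation with NaN(SiMe3)2 (THF, −78 °C), then Pd2(dba)3 and the DACH-phenyl Trost ligand (−20 °C to rt), should close ring B by Tsuji–Trost asymmetric allylic alkylation through the same allylpalladium and the same chair, giving 10. The ligand enantiomer is again chosen by a test run.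

Step 10. Oxygen may be delivered to the other face of the phenol ring: the half-chair with a pseudo-axial C1 methyl exposes the face syn to the propanoate arm, so the facial selectivity may be poor and the 4a-epimer may form in quantity. Prolonged irradiation may also start an ene reaction at the isopropenyl group. The fallback replaces a single substrate-controlled pass by a separation and recycling loop. It sets out from the photooxygenation mixture made from 13 and comes back at 13. After chromatography, the unwanted methyl 3-[(1R,2R,4aS)-5-ethenyl-4a-hydroperoxy-1,6-dimethyl-7-oxo-2-(prop-1-en-2-yl)-1,2,3,4,4a,7-hexahydronaphthalen-1-yl]propanoate F3 is treated with Zn dust in AcOH/THF at rt. This reduces the hydroperoxide to the quinol and rearomatises it reductively (a known reduction of para-quinols to phenols), returning phenol 13 for another pass.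

Step 5. The bulky, basic carboxylate ylide may enolise the hindered ortho-iodoacetophenone instead of adding to it, so that conversion stalls. The fallback adds the three-carbon arm to an aldehyde instead. It sets out from 5 and comes back at 10. Methoxymethylenation of 5 with the small, reactive ylide from Ph3P(CH2OMe)Cl and KOC(CH3)3 (THF, 0 °C) should give {3-chloro-4-iodo-5-(1-methoxyprop-1-en-2-yl)-2-methylphenoxy}tri(propan-2-yl)silane F4. Hydrolysis (aqueous HCO2H, THF, rt) should give racemic 2-[3-chloro-2-iodo-4-methyl-5-(triisopropylsilyloxy)phenyl]propanal F5. Wittig reaction with Ph3P=CHCO2Me (CH2Cl2, rt) should give racemic methyl (2E)-4-[3-chloro-2-iodo-4-methyl-5-(triisopropylsilyloxy)phenyl]pent-2-enoate F6. F6 is the conjugated isomer of 7 and gives the same dienolate, so it is submitted to step 6 in place of 7 and delivers 10.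

Further compounds
F1 | step 6 | methyl (3E)-4-[2-(but-3-en-1-yl)-3-chloro-4-methyl-5-(triisopropylsilyloxy)phenyl]pent-3-enoate | C/C(=C\CC(=O)OC)c1cc(O[Si](C(C)C)(C(C)C)C(C)C)c(C)c(Cl)c1CCC=C
F2 | step 6 | methyl (3E)-4-{2-[(3E)-5-acetoxy-4-methylpent-3-en-1-yl]-3-chloro-4-methyl-5-(triisopropylsilyloxy)phenyl}pent-3-enoate | C/C(=C\CC(=O)OC)c1cc(O[Si](C(C)C)(C(C)C)C(C)C)c(C)c(Cl)c1CC/C=C(\C)COC(C)=O
F3 | step 10 | methyl 3-[(1R,2R,4aS)-5-ethenyl-4a-hydroperoxy-1,6-dimethyl-7-oxo-2-(prop-1-en-2-yl)-1,2,3,4,4a,7-hexahydronaphthalen-1-yl]propanoate | C=CC1=C(C)C(=O)C=C2[C@@]1(OO)CC[C@H](C(=C)C)[C@@]2(C)CCC(=O)OC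
F4 | step 5 | {3-chloro-4-iodo-5-(1-methoxyprop-1-en-2-yl)-2-methylphenoxy}tri(propan-2-yl)silane (E/Z mixture) | COC=C(C)c1cc(O[Si](C(C)C)(C(C)C)C(C)C)c(C)c(Cl)c1I
F5 | step 5 | 2-[3-chloro-2-iodo-4-methyl-5-(triisopropylsilyloxy)phenyl]propanal (racemic) | CC(C=O)c1cc(O[Si](C(C)C)(C(C)C)C(C)C)c(C)c(Cl)c1I
F6 | step 5 | methyl (2E)-4-[3-chloro-2-iodo-4-methyl-5-(triisopropylsilyloxy)phenyl]pent-2-enoate (racemic) | CC(/C=C/C(=O)OC)c1cc(O[Si](C(C)C)(C(C)C)C(C)C)c(C)c(Cl)c1I
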